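**Retrosynthetic overview**
- Dinklagin A (C25H26O4) is an isomer of an open-chain enone-yne. Both oxygen heterocycles are cut at once: O1–C2 of ring C (retro-oxa-Michael) and the aryl–CH= bond of ring D (retro-hydroarylation).
- This gives a 2'-hydroxychalcone whose ring B carries a 1,1-dimethylpropargyl ether. Its enone C=C is cut (retro-Claisen–Schmidt) into a C-prenylated resacetophenone and an O-propargylated 4-hydroxybenzaldehyde.
- The prenyl group comes from 2-methylbut-3-en-2-ol (Friedel–Crafts) and the propargyl ether from 3-chloro-3-methylbut-1-yne. No protecting groups are used.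
- Ring order: rings A and B are bought. Ring D and then ring C close in one flask in the last step, which also sets the only stereocenter (2S).

The route is written for the thiourea pseudoenantiomer that gives the 2S series; the first run is checked by chiral HPLC and circular dichroism.

**Step 1**
Reactants: 1 resacetophenone (2,4-dihydroxyacetophenone); 2 2-methylbut-3-en-2-ol
Product: 3 1-[2,4-dihydroxy-5-(3-methylbut-2-en-1-yl)phenyl]ethan-1-one
Conditions: BF3·OEt2 (0.4 equiv), dioxane, 23 °C, 3 h; chromatography
Reagents that add atoms: none
Why: Friedel–Crafts prenylation in which BF3 ionises the tertiary allylic alcohol to the dimethylallyl cation, which attacks through its primary end at C5 (ortho to the free 4-OH, para to the chelated 2-OH, less crowded than C3), so the 5-prenyl ketone is the main C-alkylation product (modest yield from very cheap materials) and is separated from the 3-prenyl isomer; no stereocenter is formed.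

**Step 2**
Reactants: 4 4-hydroxybenzaldehyde; 5 3-chloro-3-methylbut-1-yne
Product: 6 4-[(2-methylbut-3-yn-2-yl)oxy]benzaldehyde
Conditions: K2CO3 (2 equiv), KI (0.1 equiv), CuI (2 mol%), DMF, 60 °C, 16 h
Reagents that add atoms: none
Why: Copper-assisted Williamson-type O-alkylation of the phenoxide by the tertiary propargylic chloride, run well below the temperature at which the aryl propargyl ether would rearrange, so the alkyne is kept for the last step and the aldehyde is untouched.

**Step 3**
Reactants: 3 1-[2,4-dihydroxy-5-(3-methylbut-2-en-1-yl)phenyl]ethan-1-one; 6 4-[(2-methylbut-3-yn-2-yl)oxy]benzaldehyde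
Product: 7 (E)-1-[2,4-dihydroxy-5-(3-methylbut-2-en-1-yl)phenyl]-3-{4-[(2-methylbut-3-yn-2-yl)oxy]phenyl}prop-2-en-1-one
Conditions: KOH (50% aq, 12 equiv), EtOH, N2, 23 °C, 48 h; then 1 M HCl, 0 °C, to pH 5
Reagents that add atoms: none
Why: Claisen–Schmidt condensation of the unprotected methyl ketone with a non-enolisable aldehyde, in which the E enone forms by E1cB loss of water and stays open as its phenoxide in strong base, while the prenyl group, the tertiary ether (no propargylic hydrogen) and the terminal alkyne are inert to aqueous ethanolic KOH.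

**Step 4**
Reactants: 7 (E)-1-[2,4-dihydroxy-5-(3-methylbut-2-en-1-yl)phenyl]-3-{4-[(2-methylbut-3-yn-2-yl)oxy]phenyl}prop-2-en-1-one
Product: 9 (2S)-dinklagin A, via chromene chalcone 8 (not isolated)
Conditions: Ph3PAuNTf2 (2 mol%), 4 Å MS, CH2Cl2, 23 °C, 2 h; then in the same flask toluene, the N-[3,5-bis(trifluoromethyl)phenyl]thiourea of 9-amino-9-deoxy-epi-quinidine or 9-amino-9-deoxy-epi-quinine (20 mol%, the pseudoenantiomer that delivers 2S), 25 °C, 72–96 h, dark; direct chromatography on acid-washed SiO2, recrystallisation
Reagents that add atoms: none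
Why: Proposed new method: a one-flask relay of two known cycloisomerisation types not yet combined or run on an unprotected substrate like this, in which cationic monovalent gold first activates the terminal alkyne for 6-endo-dig hydroarylation at either of the two equivalent carbons ortho to the ether oxygen and closes ring D (closest known type: gold-catalysed cyclisation of aryl 1,1-dimethylpropargyl ethers to 2,2-dimethyl-2H-chromenes), after which the sulfur and amine donors of the added organocatalyst shut the gold down and the bifunctional catalyst hydrogen-bonds the enone carbonyl while its quinuclidine deprotonates the chelated 2'-OH, so the phenoxide adds 6-endo-trig to one face of the enone in an intramolecular oxa-Michael reaction that closes ring C and sets C2 as S (closest known type: chalcone-isomerase-like thiourea-catalysed cyclisation of 2'-hydroxychalcones), with the prenyl group, the free 4'-OH and the chromene alkene inert to both catalysts at room temperature.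

**Compound list**
1 | 2,4-dihydroxyacetophenone | CC(=O)c1ccc(O)cc1O | starting material
2 | 2-methylbut-3-en-2-ol | C=CC(C)(C)O | starting material
3 | 1-[2,4-dihydroxy-5-(3-methylbut-2-en-1-yl)phenyl]ethan-1-one | CC(=O)c1cc(CC=C(C)C)c(O)cc1O | intermediate
4 | 4-hydroxybenzaldehyde | O=Cc1ccc(O)cc1 | starting material
5 | 3-chloro-3-methylbut-1-yne | C#CC(C)(C)Cl | starting material
6 | 4-[(2-methylbut-3-yn-2-yl)oxy]benzaldehyde | C#CC(C)(C)Oc1ccc(C=O)cc1 | intermediate
7 | (E)-1-[2,4-dihydroxy-5-(3-methylbut-2-en-1-yl)phenyl]-3-{4-[(2-methylbut-3-yn-2-yl)oxy]phenyl}prop-2-en-1-one | CC(C)=CCc1cc(C(=O)/C=C/c2ccc(OC(C)(C)C#C)cc2)c(O)cc1O | intermediate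
8 | (E)-1-[2,4-dihydroxy-5-(3-methylbut-2-en-1-yl)phenyl]-3-(2,2-dimethyl-2H-chromen-6-yl)prop-2-en-1-one (chromene chalcone) | CC(C)=CCc1cc(C(=O)/C=C/c2ccc3c(c2)C=CC(C)(C)O3)c(O)cc1O | intermediate
9 | dinklagin A, (2S)-2-(2,2-dimethyl-2H-chromen-6-yl)-7-hydroxy-6-(3-methylbut-2-en-1-yl)-2,3-dihydro-4H-chromen-4-one | CC(C)=CCc1cc2c(cc1O)O[C@H](c1ccc3c(c1)C=CC(C)(C)O3)CC2=O | target

Total step count: 4. Longest linear sequence: 3 steps (1 → 3 → 7 → 9).

**Steps most likely to fail**

**Step 4.**
- Risk: the oxa-Michael closure is reversible and the enone is electron-rich, so conversion may stall and the ee may erode. The acidic 4'-OH may also tie up the amine of the catalyst.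
- Fallback: it sets out from 7 and comes back at 9. It keeps the one-flask double ring closure but moves stereocontrol to a separate resolution.
- The same Ph3PAuNTf2 cycloisomerisation of 7 gives 8. NaOAc in ethanol at 70 °C in the same flask then closes ring C without stereocontrol to give racemic dinklagin A F1.
- F1 is resolved kinetically by asymmetric transfer hydrogenation with RuCl[(R,R)-TsDPEN](p-cymene) and HCO2H/Et3N (5:2) in EtOAc at 25 °C, stopped near 52% conversion.
- The 2R ketone is reduced from the face opposite the aryl group to the cis-(2R,4R)-flavan-4-ol F2. The slower-reacting 2S ketone 9 is recovered by chromatography in at most half the mass.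

**Step 1.**
- Risk: the 3-prenyl isomer, bis-prenylation and acid-induced chroman formation keep the yield low.
- Fallback: it sets out from 1 and comes back at 3. It replaces cation chemistry with a site-defined cross-coupling.
- ICl in AcOH at 23 °C iodinates 1 at C5 to give 1-(2,4-dihydroxy-5-iodophenyl)ethanone F3.
- A Stille coupling of F3 with tributyl(3-methylbut-2-en-1-yl)stannane, Pd(PPh3)4 (5 mol%), DMF, 90 °C, places the linear prenyl group at that carbon and gives 3. The free phenols tolerate these neutral conditions.

**Step 3.**
- Risk: the dianion of 3 enolises poorly, so the condensation may be slow. Acidification can also close part of the product to racemic flavanone.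
- Fallback: it sets out from 3 (with 6) and comes back at 7. It replaces the thermodynamic condensation with a stepwise, kinetically controlled polyanion aldol followed by a separate dehydration.
- LiN(SiMe3)2 (3.3 equiv) in THF at −78 °C converts 3 into its trilithium salt (two phenoxides and the enolate).
- Addition of 6 and an acetic acid quench give the racemic β-hydroxy ketone F4.
- Pyridinium p-toluenesulfonate (10 mol%) in toluene at 60 °C dehydrates F4 to 7.

**Further compounds**
F1 | step 4 | racemic dinklagin A, 2-(2,2-dimethyl-2H-chromen-6-yl)-7-hydroxy-6-(3-methylbut-2-en-1-yl)-2,3-dihydro-4H-chromen-4-one | CC(C)=CCc1cc2c(cc1O)OC(c1ccc3c(c1)C=CC(C)(C)O3)CC2=O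
F2 | step 4 | cis-(2R,4R)-flavan-4-ol, (2R,4R)-2-(2,2-dimethyl-2H-chromen-6-yl)-6-(3-methylbut-2-en-1-yl)chromane-4,7-diol | CC(C)=CCc1cc2c(cc1O)O[C@@H](c1ccc3c(c1)C=CC(C)(C)O3)C[C@H]2O
F3 | step 1 | 1-(2,4-dihydroxy-5-iodophenyl)ethanone | CC(=O)c1cc(I)c(O)cc1O
F4 | step 3 | racemic β-hydroxy ketone, 1-[2,4-dihydroxy-5-(3-methylbut-2-en-1-yl)phenyl]-3-hydroxy-3-{4-[(2-methylbut-3-yn-2-yl)oxy]phenyl}propan-1-one | CC(C)=CCc1cc(C(=O)CC(O)c2ccc(OC(C)(C)C#C)cc2)c(O)cc1O
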